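**Plan**

- Numbering follows the chain: C1 (macrolactone C=O) to C23 (δ-lactone C=O); O19 and O21 are the oxygens on C19 and C21. Retrosynthetic cuts, in order: C16–C17 (diene), O21–C1 (macrolactone), O6–C3 (furanone), C4–C5, C8–C9; in the δ-lactone O19–C23, then C20–C21 and C22–C23 together.
- Feature used: in the δ-lactone ring (O19–C23–C22–C21–C20–C19) the edge C21–C22 is a two-carbon unit with O on C21 and Me on C22, flanked by the methylene C20 and the acyl carbon C23. An (E)-propenyl group on boron supplies this edge: C20 migrates from boron to C21, C23 arrives at C22 as a methoxycarbonyl electrophile, and the C21–B bond stands in for C21–O.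
- Forward: δ-lactone first (steps 1–9, ring closed by O19 acylation); chain C5–C16 by crotylboration and aldol, with a dioxinone as C1–C4 (steps 10–28); Stille union at C16–C17; the 21-membered ring by acylketene trapping at O21; the furanone ring by cyclodehydration; desilylation.
- Stereochemistry: C19 from Sharpless epoxidation; C21/C22 from the key step (alkene geometry, ligand, C–B oxidation with retention); C14 from (R)-2-methylglycidol; C10/C11 from tartrate crotylboration; C6 from D-glycerate; C8/C9 from a titanium aldol; C7 from hydroxyl-directed reduction; both diene double bonds E from Takai-type olefination and syn hydrozirconation.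

Key step: step 5

Remark: the sense of induction of (Sp,Sp)-MandyPhos in step 5 is assumed by analogy with aryl electrophiles; its enantiomer is used if the sense proves opposite.
Remark: Bu3SnCHBr2 (step 9) is taken as prepared beforehand from CH2Br2, LDA and Bu3SnCl; compounds 1, 6, 15, 28 and 40 are taken as catalogue compounds.

**Route**

Step 1
Reactants: 1 2-methylidenebutan-1-ol
Product: 2 (S)-(2-ethyloxiran-2-yl)methanol
Conditions: Ti(OiPr)4 (cat.), L-(+)-DIPT, t-BuOOH, 4 Å MS, CH2Cl2, −20 °C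
Reagents that add atoms: tert-butyl hydroperoxide, CC(C)(C)OO
Why: Sharpless asymmetric epoxidation of a 2-substituted allylic alcohol, in which the L-tartrate–titanium complex should deliver oxygen to the face that gives the (S)-epoxide, the future C19.

Step 2
Reactants: 2 (S)-(2-ethyloxiran-2-yl)methanol
Product: 3 (R)-tert-butyl[(2-ethyloxiran-2-yl)methoxy]dimethylsilane
Conditions: TBSCl, imidazole, DMF, rt
Reagents that add atoms: tert-butyldimethylsilyl chloride, CC(C)(C)[Si](C)(C)Cl
Why: Silyl ether formation at the primary alcohol, which leaves the epoxide and its stereocentre untouched (the descriptor changes by priority only).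

Step 3
Reactants: 3 (R)-tert-butyl[(2-ethyloxiran-2-yl)methoxy]dimethylsilane
Product: 4 (S)-1-[(tert-butyldimethylsilyl)oxy]-2-[(4,4,5,5-tetramethyl-1,3,2-dioxaborolan-2-yl)methyl]butan-2-ol
Conditions: B2pin2, CuCl (cat.), Xantphos (cat.), KOt-Bu (cat.), MeOH, THF, rt
Reagents that add atoms: bis(pinacolato)diboron, CC1(C)OB(OC1(C)C)B1OC(C)(C)C(C)(C)O1
Why: CuCl-catalysed borylative ring opening of an epoxide, in which the Cu–B nucleophile attacks the unhindered CH2 terminus in SN2 fashion, so the quaternary centre keeps its configuration and the CH2–B carbon (C20) is in place.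

Step 4
Reactants: 4 (S)-1-[(tert-butyldimethylsilyl)oxy]-2-[(pinacolboryl)methyl]butan-2-ol
Product: 5 tertiary triethylsilyl ether of 4
Conditions: TESOTf, 2,6-lutidine, CH2Cl2, −78 to 0 °C
Reagents that add atoms: triethylsilyl trifluoromethanesulfonate, CC[Si](CC)(CC)OS(=O)(=O)C(F)(F)F
Why: Silyl triflate silylation of the hindered tertiary alcohol, which prevents alkoxide formation and makes the β-oxygen a poor leaving group in the ate complex of step 5.

Step 5
Reactants: 5 tertiary triethylsilyl ether of 4; 6 (E)-1-bromoprop-1-ene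
Product: 9 methyl (2S,3S,5R)-5-{[(tert-butyldimethylsilyl)oxy]methyl}-2-methyl-3-(pinacolboryl)-5-[(triethylsilyl)oxy]heptanoate, via (E)-prop-1-enyllithium 7 (not isolated), via lithium propenylboronate complex 8 (not isolated)
Conditions: 6, t-BuLi (2 equiv), Et2O, −78 °C; 5, THF, −78 to 0 °C; then Pd(OAc)2 (cat.), (Sp,Sp)-MandyPhos (cat.), KOTf, ClCO2Me, THF, 40 °C
Reagents that add atoms: tert-butyllithium, [Li]C(C)(C)C (lithium of 7 and 8 only); methyl chloroformate, COC(=O)Cl
Why: Proposed new method: 7 adds to the boron of 5 to give ate complex 8; zerovalent palladium (from Pd(OAc)2 and the diphosphine) inserts into the C–Cl bond of methyl chloroformate, the resulting methoxycarbonyl complex of divalent palladium binds the propenyl π bond of 8 and triggers a 1,2-metallate shift in which the C20 methylene migrates from boron to C21 anti to palladium while Pd–C22 forms, and C–C reductive elimination then makes C22–C23, so that C20–C21 and C22–C23 arise in one catalytic turnover. The closest known reaction type is the palladium-catalysed conjunctive cross-coupling of alkenylboron ate complexes with aryl or alkenyl triflates and with acyl-type chlorides; the extension lies in the alkoxycarbonyl electrophile and in the β-methyl alkenyl group on a pinacol boronate. No ring is closed here: the step lays down the C20–C23 edge of the δ-lactone as an open chain, and the ring is closed through O19–C23 in step 7. C21 and C22 are the new stereocentres: their relative configuration (B and Me anti in the zigzag, hence cis on the lactone) follows from stereospecific anti addition across the (E)-alkene, and their absolute configuration from the alkene face selected by the planar-chiral diphosphine, which should override the remote C19 centre. The step needs migration of the alkyl group and not of a pinacol oxygen (inherent), a metallate shift faster than direct propenyl transfer to palladium (wide-bite-angle ligand, halide scavenged by KOTf), and survival of the β-silyloxy boronate without elimination (poor leaving ability of the silyl ether, mild temperature).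

Step 6
Reactants: 9 methyl (2S,3S,5R)-5-{[(tert-butyldimethylsilyl)oxy]methyl}-2-methyl-3-(pinacolboryl)-5-[(triethylsilyl)oxy]heptanoate
Product: 10 methyl (2S,3S,5R)-5-{[(tert-butyldimethylsilyl)oxy]methyl}-3-hydroxy-2-methyl-5-[(triethylsilyl)oxy]heptanoate
Conditions: 30% H2O2, pH 7 phosphate buffer, THF, 0 °C to rt
Reagents that add atoms: hydrogen peroxide, OO
Why: Oxidation of the secondary alkylboronate (carbon shifts from boron to oxygen with retention) gives the C21 hydroxyl with the configuration set in step 5, and the neutral buffer spares the methyl ester.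

Step 7
Reactants: 10 methyl (2S,3S,5R)-5-{[(tert-butyldimethylsilyl)oxy]methyl}-3-hydroxy-2-methyl-5-[(triethylsilyl)oxy]heptanoate
Product: 12 (3S,4S,6R)-6-ethyl-4-hydroxy-6-(hydroxymethyl)-3-methyloxan-2-one, via triol methyl ester 11 (not isolated)
Conditions: TsOH·H2O (cat.), MeOH, rt; then PhMe, 50 °C
Reagents that add atoms: none
Why: Acid methanolysis of both silyl ethers followed by acid-catalysed lactonisation, in which the tertiary C19 hydroxyl closes the six-membered δ-lactone (acyl substitution at C23) in preference to the seven-membered ring from the primary hydroxyl; no stereocentre is involved.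

Step 8
Reactants: 12 (3S,4S,6R)-6-ethyl-4-hydroxy-6-(hydroxymethyl)-3-methyloxan-2-one
Product: 13 (2R,4S,5S)-2-ethyl-4-hydroxy-5-methyl-6-oxooxane-2-carbaldehyde
Conditions: TEMPO (cat.), PhI(OAc)2, CH2Cl2, rt
Reagents that add atoms: none
Why: Oxoammonium (TEMPO) oxidation is selective for the primary over the secondary alcohol, and the trans relation of C21–O and the C19 formyl group on the ring prevents lactol formation.

Step 9
Reactants: 13 (2R,4S,5S)-2-ethyl-4-hydroxy-5-methyl-6-oxooxane-2-carbaldehyde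
Product: 14 (3S,4S,6R)-6-ethyl-4-hydroxy-3-methyl-6-[(E)-2-(tributylstannyl)ethenyl]oxan-2-one
Conditions: CrCl2, Bu3SnCHBr2, LiI, THF/DMF, rt
Reagents that add atoms: (dibromomethyl)tributylstannane, CCCC[Sn](CCCC)(CCCC)C(Br)Br
Why: Takai-type CrCl2-mediated stannylolefination of the aldehyde through a geminal dichromium species should give the (E)-alkenylstannane (C17=C18) and tolerates the free hydroxyl and the lactone.

Step 10
Reactants: 15 (R)-(2-methyloxiran-2-yl)methanol
Product: 16 (S)-2-methylhex-5-ene-1,2-diol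
Conditions: CH2=CHCH2MgCl (3 equiv), CuI (cat.), THF, −40 to 0 °C
Reagents that add atoms: allylmagnesium chloride, C=CC[Mg]Cl
Why: CuI-catalysed Grignard opening of the 2,2-disubstituted epoxide at its CH2 terminus (SN2), so the tertiary centre (C14) comes unchanged from the chiral-pool epoxide.

Step 11
Reactants: 16 (S)-2-methylhex-5-ene-1,2-diol
Product: 17 (S)-2-methyl-1,2-bis[(triethylsilyl)oxy]hex-5-ene
Conditions: TESOTf (2.4 equiv), 2,6-lutidine, CH2Cl2, −78 to 0 °C
Reagents that add atoms: triethylsilyl trifluoromethanesulfonate, CC[Si](CC)(CC)OS(=O)(=O)C(F)(F)F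
Why: Exhaustive silyl ether formation with the silyl triflate protects the primary and the tertiary hydroxyl in one operation.

Step 12
Reactants: 17 (S)-2-methyl-1,2-bis[(triethylsilyl)oxy]hex-5-ene
Product: 18 (S)-2-methyl-2-[(triethylsilyl)oxy]hex-5-enal
Conditions: (COCl)2, DMSO, CH2Cl2, −78 to −30 °C; Et3N
Reagents that add atoms: none
Why: Swern oxidation acts directly on a primary triethylsilyl ether (the activated sulfoxide attacks the unhindered ether oxygen) while the tertiary silyl ether is inert.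

Step 13
Reactants: 18 (S)-2-methyl-2-[(triethylsilyl)oxy]hex-5-enal
Product: 19 (S)-[(1,1-dibromo-3-methylhepta-1,6-dien-3-yl)oxy]triethylsilane
Conditions: CBr4, PPh3, 2,6-lutidine, CH2Cl2, 0 °C
Reagents that add atoms: carbon tetrabromide, BrC(Br)(Br)Br
Why: First stage of the Corey–Fuchs alkyne synthesis (dibromoolefination) on a non-enolisable aldehyde.

Step 14
Reactants: 19 (S)-[(1,1-dibromo-3-methylhepta-1,6-dien-3-yl)oxy]triethylsilane
Product: 21 (S)-triethyl[(4-methyloct-7-en-2-yn-4-yl)oxy]silane, via lithium acetylide 20 (not isolated)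
Conditions: n-BuLi (2.2 equiv), THF, −78 °C; then MeI, −78 °C to rt
Reagents that add atoms: n-butyllithium, [Li]CCCC (lithium of 20 only); iodomethane, CI
Why: Second stage of the Corey–Fuchs sequence: Br–Li exchange and Fritsch–Buttenberg–Wiechell rearrangement give the lithium acetylide, which is methylated in the same flask to supply the C16 methyl group.

Step 15
Reactants: 21 (S)-triethyl[(4-methyloct-7-en-2-yn-4-yl)oxy]silane
Product: 23 (S)-4-methyl-4-[(triethylsilyl)oxy]hept-5-ynal, via 1,2-diol 22 (not isolated)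
Conditions: OsO4 (cat.), NaIO4, 2,6-lutidine, dioxane/H2O, rt
Reagents that add atoms: osmium tetroxide, O=[Os](=O)(=O)=O; sodium periodate, [Na+].[O-]I(=O)(=O)=O
Why: Lemieux–Johnson oxidation cleaves the terminal alkene through its diol, while the internal alkyne reacts far more slowly with OsO4.

Step 16
Reactants: 23 (S)-4-methyl-4-[(triethylsilyl)oxy]hept-5-ynal
Product: 24 (3S,4R,7S)-3,7-dimethyl-7-[(triethylsilyl)oxy]dec-1-en-8-yn-4-ol
Conditions: (R,R)-diisopropyl tartrate (E)-crotylboronate, 4 Å MS, PhMe, −78 °C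
Reagents that add atoms: diisopropyl (4R,5R)-2-[(E)-but-2-enyl]-1,3,2-dioxaborolane-4,5-dicarboxylate, CC(C)OC(=O)[C@@H]1OB(C/C=C/C)O[C@H]1C(=O)OC(C)C
Why: Roush crotylboration through a chair (Zimmerman–Traxler) transition state, in which the (E)-crotyl group gives the 10,11-anti relationship and the (R,R)-tartrate directs attack to the Si face of the aldehyde, setting C10 and C11.

Step 17
Reactants: 24 (3S,4R,7S)-3,7-dimethyl-7-[(triethylsilyl)oxy]dec-1-en-8-yn-4-ol
Product: 25 (3S,4R,7S)-4-methoxy-3,7-dimethyl-7-[(triethylsilyl)oxy]dec-1-en-8-yne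
Conditions: NaH, MeI, THF, 0 °C to rt
Reagents that add atoms: iodomethane, CI
Why: Williamson etherification of the secondary alkoxide installs the C11 methyl ether without touching any stereocentre.

Step 18
Reactants: 25 (3S,4R,7S)-4-methoxy-3,7-dimethyl-7-[(triethylsilyl)oxy]dec-1-en-8-yne
Product: 27 (2R,3R,6S)-3-methoxy-2,6-dimethyl-6-[(triethylsilyl)oxy]non-7-ynal, via 1,2-diol 26 (not isolated)
Conditions: OsO4 (cat.), NaIO4, 2,6-lutidine, dioxane/H2O, rt
Reagents that add atoms: osmium tetroxide, O=[Os](=O)(=O)=O; sodium periodate, [Na+].[O-]I(=O)(=O)=O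
Why: Lemieux–Johnson oxidation of the vinyl group under buffered conditions gives the α-methyl aldehyde (C9), which is used crude to avoid epimerisation at C10.

Step 19
Reactants: 28 methyl (R)-2,2-dimethyl-1,3-dioxolane-4-carboxylate
Product: 30 (R)-1-(2,2-dimethyl-1,3-dioxolan-4-yl)propan-1-one, via Weinreb amide 29 (not isolated)
Conditions: MeNHOMe·HCl, i-PrMgCl, THF, −20 °C; then EtMgBr, 0 °C
Reagents that add atoms: N,O-dimethylhydroxylamine hydrochloride, CNOC.Cl (in 29 only); ethylmagnesium bromide, CC[Mg]Br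
Why: Weinreb ketone synthesis in one flask, in which the chelated tetrahedral adduct of the amide with EtMgBr stops at the ketone stage and shields the α-stereocentre (C6) from enolisation.

Step 20
Reactants: 30 (R)-1-(2,2-dimethyl-1,3-dioxolan-4-yl)propan-1-one; 27 (2R,3R,6S)-3-methoxy-2,6-dimethyl-6-[(triethylsilyl)oxy]non-7-ynal
Product: 32 C5–C16 aldol adduct (C7 ketone; 9-OH; 8,9-syn; 9,10-anti; 5,6-O-isopropylidene), via titanium enolate 31 (not isolated)
Conditions: 30, TiCl4, i-Pr2NEt, CH2Cl2, −78 °C; then 27, −78 °C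
Reagents that add atoms: titanium tetrachloride, Cl[Ti](Cl)(Cl)Cl (titanium of 31 only)
Why: TiCl4-mediated syn-aldol reaction through a chair transition state, in which the C6 alkoxy group fixes the face of the (Z)-enolate (6-O/8-Me syn), the Z geometry gives 8,9-syn, and the anti-Felkin preference of Z enolates with α-methyl aldehydes gives 9,10-anti.

Step 21
Reactants: 32 C5–C16 aldol adduct
Product: 33 C5–C16 7,9-anti diol (5,6-O-isopropylidene)
Conditions: Me4NBH(OAc)3, MeCN/AcOH, −30 °C
Reagents that add atoms: none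
Why: Evans–Saksena reduction, in which the C9 hydroxyl binds the acetoxyborohydride and delivers hydride intramolecularly to C7, should give the 7,9-anti diol.

Step 22
Reactants: 33 C5–C16 7,9-anti diol
Product: 34 7,9-O-di-tert-butylsilylene derivative of 33
Conditions: t-Bu2Si(OTf)2, 2,6-lutidine, CH2Cl2, 0 °C
Reagents that add atoms: di-tert-butylsilyl bis(trifluoromethanesulfonate), CC(C)(C)[Si](OS(=O)(=O)C(F)(F)F)(OS(=O)(=O)C(F)(F)F)C(C)(C)C
Why: Cyclic silylene formation ties the 1,3-diol into a six-membered ring that resists mild acid and base but is labile to fluoride.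

Step 23
Reactants: 34 7,9-O-di-tert-butylsilylene derivative of 33
Product: 35 C5–C16 5,6,14-triol (7,9-silylene, alkyne)
Conditions: CSA (cat.), MeOH, rt
Reagents that add atoms: none
Why: Acid-catalysed transacetalisation removes the terminal acetonide and the tertiary triethylsilyl ether while the silylene stays, and the propargylic tertiary alcohol does not ionise under these conditions.

Step 24
Reactants: 35 C5–C16 5,6,14-triol
Product: 36 C5–C16 5,6,14-tris(triethylsilyl) ether (7,9-silylene, alkyne)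
Conditions: TESOTf (3.6 equiv), 2,6-lutidine, CH2Cl2, −78 to 0 °C
Reagents that add atoms: triethylsilyl trifluoromethanesulfonate, CC[Si](CC)(CC)OS(=O)(=O)C(F)(F)F
Why: Exhaustive silyl ether formation with the silyl triflate protects the C5, C6 and C14 hydroxyls in one operation.

Step 25
Reactants: 36 C5–C16 5,6,14-tris(triethylsilyl) ether
Product: 38 C5–C16 (E)-C16 alkenyl iodide (tris-triethylsilyl ether), via alkenylzirconocene chloride 37 (not isolated)
Conditions: Cp2Zr(H)Cl, THF, 50 °C; then I2, 0 °C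
Reagents that add atoms: Cp2Zr(H)Cl, Cl[ZrH](C1C=CC=C1)C1C=CC=C1 (zirconium of 37 only); iodine, II
Why: Hydrozirconation–iodination, in which syn addition of Zr–H places zirconium on the less hindered alkyne carbon C16 and iodinolysis with retention gives the (E)-2-iodoalkene, fixing the C15=C16 geometry.

Step 26
Reactants: 38 C5–C16 (E)-C16 alkenyl iodide (tris-triethylsilyl ether)
Product: 39 C5 aldehyde (6-OTES, 14-OTES, 7,9-silylene, alkenyl iodide)
Conditions: (COCl)2, DMSO, CH2Cl2, −78 to −30 °C; i-Pr2NEt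
Reagents that add atoms: none
Why: Swern oxidation of the primary triethylsilyl ether gives the C5 aldehyde while the secondary C6 and tertiary C14 silyl ethers stay in place, and the hindered amine limits epimerisation at C6.

Step 27
Reactants: 40 2,2,6-trimethyl-4H-1,3-dioxin-4-one; 39 C5 aldehyde
Product: 42 C1–C16 vinylogous aldol adduct (C5 carbinol as both epimers), via lithium dienolate 41 (not isolated)
Conditions: 40, LDA, THF, −78 °C; then 39, −78 °C
Reagents that add atoms: lithium diisopropylamide, [Li]N(C(C)C)C(C)C (lithium of 41 only)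
Why: Vinylogous aldol addition of the dioxinone dienolate through its γ-carbon (C4) to the aldehyde; the C5 configuration is irrelevant because this carbon is oxidised in the next step.

Step 28
Reactants: 42 C1–C16 vinylogous aldol adduct
Product: 43 C1–C16 β-keto dioxinone (C5 ketone, (E)-C16 alkenyl iodide)
Conditions: Dess–Martin periodinane, NaHCO3, CH2Cl2, 0 °C to rt
Reagents that add atoms: none
Why: Dess–Martin oxidation of the secondary alcohol to the C5 ketone under buffered conditions that should not epimerise C6.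

Step 29
Reactants: 14 (3S,4S,6R)-6-ethyl-4-hydroxy-3-methyl-6-[(E)-2-(tributylstannyl)ethenyl]oxan-2-one; 43 C1–C16 β-keto dioxinone
Product: 44 open-chain (15E,17E)-diene with free C21 hydroxyl and intact dioxinone
Conditions: Pd2(dba)3 (cat.), AsPh3, NMP, rt
Reagents that add atoms: none
Why: Stille cross-coupling of the alkenyl iodide with the alkenylstannane proceeds with retention at both double bonds, giving the (15E,17E)-diene, and tolerates the free hydroxyl and the dioxinone.

Step 30
Reactants: 44 open-chain (15E,17E)-diene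
Product: 46 macrocyclic 3,5-diketo ester (21-membered lactone), via acylketene 45 (not isolated)
Conditions: PhMe (0.5 mM), 110 °C
Reagents that add atoms: none
Why: Thermal retro-hetero-Diels–Alder loss of acetone from the dioxinone gives an acylketene that is trapped by the C21 hydroxyl (acylketene macrolactonisation), closing the 21-membered ring under neutral conditions that spare the β-acyloxy lactone.

Step 31
Reactants: 46 macrocyclic 3,5-diketo ester
Product: 48 protected target (furanone; 7,9-silylene; 14-OTES), via C6 hydroxy diketone 47 (not isolated)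
Conditions: PPTS (cat.), MeOH/CH2Cl2, 0 °C
Reagents that add atoms: none
Why: Selective acid methanolysis of the secondary α-keto triethylsilyl ether frees the C6 hydroxyl, which adds to the C3 ketone (five-membered hemiketal) and dehydrates to the 3(2H)-furanone; C6 keeps its configuration because its C–O bond is not broken.

Step 32
Reactants: 48 protected target
Product: 49 target CNP0226414.1
Conditions: HF·pyridine, pyridine, THF, 0 °C to rt
Reagents that add atoms: none
Why: Fluoride-mediated desilylation removes the silylene and the tertiary triethylsilyl ether under buffered conditions that should not ionise the tertiary allylic C14–O and C19–O bonds.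

**Compound list**

1 | 2-methylidenebutan-1-ol | C=C(CC)CO | starting material
2 | (S)-(2-ethyloxiran-2-yl)methanol | CC[C@]1(CO)CO1 | intermediate
3 | (R)-tert-butyl[(2-ethyloxiran-2-yl)methoxy]dimethylsilane | CC[C@]1(CO[Si](C)(C)C(C)(C)C)CO1 | intermediate
4 | (S)-1-[(tert-butyldimethylsilyl)oxy]-2-[(4,4,5,5-tetramethyl-1,3,2-dioxaborolan-2-yl)methyl]butan-2-ol | CC[C@](O)(CO[Si](C)(C)C(C)(C)C)CB1OC(C)(C)C(C)(C)O1 | intermediate
5 | tertiary triethylsilyl ether of 4 | CC[C@](O[Si](CC)(CC)CC)(CO[Si](C)(C)C(C)(C)C)CB1OC(C)(C)C(C)(C)O1 | intermediate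
6 | (E)-1-bromoprop-1-ene | C/C=C/Br | starting material
7 | (E)-prop-1-enyllithium | [Li]/C=C/C | intermediate
8 | lithium (E)-prop-1-enyl pinacolatoborate complex of 5 | [Li+].CC[C@](O[Si](CC)(CC)CC)(CO[Si](C)(C)C(C)(C)C)C[B-]1(/C=C/C)OC(C)(C)C(C)(C)O1 | intermediate
9 | methyl (2S,3S,5R)-5-{[(tert-butyldimethylsilyl)oxy]methyl}-2-methyl-3-(4,4,5,5-tetramethyl-1,3,2-dioxaborolan-2-yl)-5-[(triethylsilyl)oxy]heptanoate | CC[C@](O[Si](CC)(CC)CC)(CO[Si](C)(C)C(C)(C)C)C[C@H](B1OC(C)(C)C(C)(C)O1)[C@H](C)C(=O)OC | intermediate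
10 | methyl (2S,3S,5R)-5-{[(tert-butyldimethylsilyl)oxy]methyl}-3-hydroxy-2-methyl-5-[(triethylsilyl)oxy]heptanoate | CC[C@](O[Si](CC)(CC)CC)(CO[Si](C)(C)C(C)(C)C)C[C@H](O)[C@H](C)C(=O)OC | intermediate
11 | methyl (2S,3S,5R)-3,5-dihydroxy-5-(hydroxymethyl)-2-methylheptanoate | CC[C@](O)(CO)C[C@H](O)[C@H](C)C(=O)OC | intermediate
12 | (3S,4S,6R)-6-ethyl-4-hydroxy-6-(hydroxymethyl)-3-methyloxan-2-one | CC[C@]1(CO)C[C@H](O)[C@H](C)C(=O)O1 | intermediate
13 | (2R,4S,5S)-2-ethyl-4-hydroxy-5-methyl-6-oxooxane-2-carbaldehyde | CC[C@]1(C=O)C[C@H](O)[C@H](C)C(=O)O1 | intermediate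
14 | (3S,4S,6R)-6-ethyl-4-hydroxy-3-methyl-6-[(E)-2-(tributylstannyl)ethenyl]oxan-2-one | CC[C@]1(/C=C/[Sn](CCCC)(CCCC)CCCC)C[C@H](O)[C@H](C)C(=O)O1 | intermediate
15 | (R)-(2-methyloxiran-2-yl)methanol | OC[C@]1(C)CO1 | starting material
16 | (S)-2-methylhex-5-ene-1,2-diol | OC[C@@](C)(O)CCC=C | intermediate
17 | (S)-2-methyl-1,2-bis[(triethylsilyl)oxy]hex-5-ene | CC[Si](CC)(CC)OC[C@@](C)(O[Si](CC)(CC)CC)CCC=C | intermediate
18 | (S)-2-methyl-2-[(triethylsilyl)oxy]hex-5-enal | O=C[C@@](C)(O[Si](CC)(CC)CC)CCC=C | intermediate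
19 | (S)-[(1,1-dibromo-3-methylhepta-1,6-dien-3-yl)oxy]triethylsilane | BrC(Br)=C[C@@](C)(O[Si](CC)(CC)CC)CCC=C | intermediate
20 | (S)-{3-methyl-3-[(triethylsilyl)oxy]hept-6-en-1-ynyl}lithium | [Li]C#C[C@@](C)(O[Si](CC)(CC)CC)CCC=C | intermediate
21 | (S)-triethyl[(4-methyloct-7-en-2-yn-4-yl)oxy]silane | CC#C[C@@](C)(O[Si](CC)(CC)CC)CCC=C | intermediate
22 | (5S)-5-methyl-5-[(triethylsilyl)oxy]oct-6-yne-1,2-diol (both C2 epimers) | CC#C[C@@](C)(O[Si](CC)(CC)CC)CCC(O)CO | intermediate
23 | (S)-4-methyl-4-[(triethylsilyl)oxy]hept-5-ynal | CC#C[C@@](C)(O[Si](CC)(CC)CC)CCC=O | intermediate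
24 | (3S,4R,7S)-3,7-dimethyl-7-[(triethylsilyl)oxy]dec-1-en-8-yn-4-ol | CC#C[C@@](C)(O[Si](CC)(CC)CC)CC[C@@H](O)[C@@H](C)C=C | intermediate
25 | (3S,4R,7S)-4-methoxy-3,7-dimethyl-7-[(triethylsilyl)oxy]dec-1-en-8-yne | CC#C[C@@](C)(O[Si](CC)(CC)CC)CC[C@@H](OC)[C@@H](C)C=C | intermediate
26 | (3S,4R,7S)-4-methoxy-3,7-dimethyl-7-[(triethylsilyl)oxy]dec-8-yne-1,2-diol (both C2 epimers) | CC#C[C@@](C)(O[Si](CC)(CC)CC)CC[C@@H](OC)[C@@H](C)C(O)CO | intermediate
27 | (2R,3R,6S)-3-methoxy-2,6-dimethyl-6-[(triethylsilyl)oxy]non-7-ynal | CC#C[C@@](C)(O[Si](CC)(CC)CC)CC[C@@H](OC)[C@@H](C)C=O | intermediate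
28 | methyl (R)-2,2-dimethyl-1,3-dioxolane-4-carboxylate | COC(=O)[C@H]1COC(C)(C)O1 | starting material
29 | (R)-N-methoxy-N,2,2-trimethyl-1,3-dioxolane-4-carboxamide | CON(C)C(=O)[C@H]1COC(C)(C)O1 | intermediate
30 | (R)-1-(2,2-dimethyl-1,3-dioxolan-4-yl)propan-1-one | CCC(=O)[C@H]1COC(C)(C)O1 | intermediate
31 | (Z)-trichlorotitanium enolate of 30 | C/C=C(\O[Ti](Cl)(Cl)Cl)[C@H]1COC(C)(C)O1 | intermediate
32 | C5–C16 aldol adduct: C7 ketone, 9-OH, 11-OMe, 14-OTES, C15≡C16–CH3, 5,6-O-isopropylidene; 6-O/8-Me syn, 8-Me/9-OH syn, 9-OH/10-Me anti; target configuration at C6, C8–C11, C14 | CC#C[C@@](C)(O[Si](CC)(CC)CC)CC[C@@H](OC)[C@@H](C)[C@@H](O)[C@H](C)C(=O)[C@H]1COC(C)(C)O1 | intermediate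
33 | C5–C16 7,9-anti diol from 32 (target configuration at C6–C11, C14) | CC#C[C@@](C)(O[Si](CC)(CC)CC)CC[C@@H](OC)[C@@H](C)[C@@H](O)[C@H](C)[C@H](O)[C@H]1COC(C)(C)O1 | intermediate
34 | 7,9-O-di-tert-butylsilylene derivative of 33 | CC#C[C@@](C)(O[Si](CC)(CC)CC)CC[C@@H](OC)[C@@H](C)[C@@H](O2)[C@H](C)[C@H](O[Si]2(C(C)(C)C)C(C)(C)C)[C@H]1COC(C)(C)O1 | intermediate
35 | C5–C16 5,6,14-triol (7,9-silylene, 11-OMe, alkyne) | CC#C[C@@](C)(O)CC[C@@H](OC)[C@@H](C)[C@@H](O2)[C@H](C)[C@H](O[Si]2(C(C)(C)C)C(C)(C)C)[C@H](O)CO | intermediate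
36 | 5,6,14-tris(triethylsilyl) ether of 35 | CC#C[C@@](C)(O[Si](CC)(CC)CC)CC[C@@H](OC)[C@@H](C)[C@@H](O2)[C@H](C)[C@H](O[Si]2(C(C)(C)C)C(C)(C)C)[C@H](O[Si](CC)(CC)CC)CO[Si](CC)(CC)CC | intermediate
37 | (E)-alkenylzirconocene chloride from 36 (Zr on C16) | Cl[Zr](C1C=CC=C1)(C1C=CC=C1)/C(C)=C/[C@@](C)(O[Si](CC)(CC)CC)CC[C@@H](OC)[C@@H](C)[C@@H](O2)[C@H](C)[C@H](O[Si]2(C(C)(C)C)C(C)(C)C)[C@H](O[Si](CC)(CC)CC)CO[Si](CC)(CC)CC | intermediate
38 | C5–C16 (E)-C16 alkenyl iodide (5,6,14-tris-OTES, 7,9-silylene) | I/C(C)=C/[C@@](C)(O[Si](CC)(CC)CC)CC[C@@H](OC)[C@@H](C)[C@@H](O2)[C@H](C)[C@H](O[Si]2(C(C)(C)C)C(C)(C)C)[C@H](O[Si](CC)(CC)CC)CO[Si](CC)(CC)CC | intermediate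
39 | C5 aldehyde (6-OTES, 14-OTES, 7,9-silylene, (E)-alkenyl iodide) | I/C(C)=C/[C@@](C)(O[Si](CC)(CC)CC)CC[C@@H](OC)[C@@H](C)[C@@H](O2)[C@H](C)[C@H](O[Si]2(C(C)(C)C)C(C)(C)C)[C@H](O[Si](CC)(CC)CC)C=O | intermediate
40 | 2,2,6-trimethyl-4H-1,3-dioxin-4-one | CC1=CC(=O)OC(C)(C)O1 | starting material
41 | lithium dienolate of 40 | [Li]OC1=CC(=C)OC(C)(C)O1 | intermediate
42 | C1–C16 vinylogous aldol adduct (dioxinone–CH2–CH(OH)–; C5 epimers) | I/C(C)=C/[C@@](C)(O[Si](CC)(CC)CC)CC[C@@H](OC)[C@@H](C)[C@@H](O2)[C@H](C)[C@H](O[Si]2(C(C)(C)C)C(C)(C)C)[C@H](O[Si](CC)(CC)CC)C(O)CC1=CC(=O)OC(C)(C)O1 | intermediate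
43 | C1–C16 β-keto dioxinone (C5 ketone, (E)-C16 alkenyl iodide) | I/C(C)=C/[C@@](C)(O[Si](CC)(CC)CC)CC[C@@H](OC)[C@@H](C)[C@@H](O2)[C@H](C)[C@H](O[Si]2(C(C)(C)C)C(C)(C)C)[C@H](O[Si](CC)(CC)CC)C(=O)CC1=CC(=O)OC(C)(C)O1 | intermediate
44 | open-chain (15E,17E)-diene: δ-lactone with free C21–OH joined at C17 to the C1–C16 β-keto dioxinone | CC[C@]1(/C=C/C(C)=C/[C@@](C)(O[Si](CC)(CC)CC)CC[C@@H](OC)[C@@H](C)[C@@H](O2)[C@H](C)[C@H](O[Si]2(C(C)(C)C)C(C)(C)C)[C@H](O[Si](CC)(CC)CC)C(=O)CC3=CC(=O)OC(C)(C)O3)C[C@H](O)[C@H](C)C(=O)O1 | intermediate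
45 | acylketene from 44 (C1=C=O, C3 and C5 ketones) | CC[C@]1(/C=C/C(C)=C/[C@@](C)(O[Si](CC)(CC)CC)CC[C@@H](OC)[C@@H](C)[C@@H](O2)[C@H](C)[C@H](O[Si]2(C(C)(C)C)C(C)(C)C)[C@H](O[Si](CC)(CC)CC)C(=O)CC(=O)C=C=O)C[C@H](O)[C@H](C)C(=O)O1 | intermediate
46 | macrocyclic 3,5-diketo ester (21-membered lactone; 6-OTES, 14-OTES, 7,9-silylene) | CC[C@]12/C=C/C(C)=C/[C@@](C)(O[Si](CC)(CC)CC)CC[C@@H](OC)[C@@H](C)[C@@H](O3)[C@H](C)[C@H](O[Si]3(C(C)(C)C)C(C)(C)C)[C@H](O[Si](CC)(CC)CC)C(=O)CC(=O)CC(=O)O[C@@H](C1)[C@H](C)C(=O)O2 | intermediate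
47 | C6 hydroxy 3,5-diketone macrocycle (14-OTES, 7,9-silylene) | CC[C@]12/C=C/C(C)=C/[C@@](C)(O[Si](CC)(CC)CC)CC[C@@H](OC)[C@@H](C)[C@@H](O3)[C@H](C)[C@H](O[Si]3(C(C)(C)C)C(C)(C)C)[C@H](O)C(=O)CC(=O)CC(=O)O[C@@H](C1)[C@H](C)C(=O)O2 | intermediate
48 | protected target: furanone macrocycle with 7,9-O-di-tert-butylsilylene and 14-OTES | CC[C@]12/C=C/C(C)=C/[C@@](C)(O[Si](CC)(CC)CC)CC[C@@H](OC)[C@@H](C)[C@@H](O4)[C@H](C)[C@H](O[Si]4(C(C)(C)C)C(C)(C)C)[C@@H]3OC(=CC3=O)CC(=O)O[C@@H](C1)[C@H](C)C(=O)O2 | intermediate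
49 | CNP0226414.1 | CC[C@]12/C=C/C(C)=C/[C@@](C)(O)CC[C@@H](OC)[C@@H](C)[C@@H](O)[C@H](C)[C@H](O)[C@@H]3OC(=CC3=O)CC(=O)O[C@@H](C1)[C@H](C)C(=O)O2 | target

**Step count and risks**

Total step count: 32. Longest linear sequence: 22 steps (steps 10–18 and 20–32, from 15).

Steps most likely to fail:

1. Step 5. Direct transfer of the propenyl group from boron to palladium (Suzuki-type coupling) or β-elimination within the ate complex may outpace the metallate shift, and catalyst control over the new centres relative to C19 may be insufficient. The fallback uses known chemistry, sets out from 3 and returns at 10. Epoxide 3 is opened at its CH2 terminus with vinylmagnesium bromide and CuI to give (R)-3-{[(tert-butyldimethylsilyl)oxy]methyl}hex-5-en-3-ol F1, which is silylated (TESOTf, 2,6-lutidine) to its triethylsilyl ether F2. Lemieux–Johnson cleavage of F2 gives the β-silyloxy aldehyde F3. Roush crotylboration of F3 with the (S,S)-tartrate (E)-crotylboronate (Re-face attack, anti) forms C21–C22 and gives the homoallylic alcohol F4. Ozonolysis of F4 in CH2Cl2/methanolic NaOH converts the vinyl group directly into the methyl ester 10.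

2. Step 30. Intramolecular O-acylation of the C5 enol by the acylketene (pyranone formation) or oligomerisation may compete with closure of the large ring. The fallback closes the ring at C16–C17 instead, sets out from 14 and 43 and returns at 46. Heating 43 with 14 in concentrated toluene solution lets the acylketene be trapped bimolecularly by the C21 hydroxyl, giving the open-chain ester F5 that carries both the alkenyl iodide and the alkenylstannane. An intramolecular Stille coupling of F5 at high dilution (Pd2(dba)3, AsPh3) then gives 46.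

3. Step 20. Facial selectivity may erode in this triply stereodifferentiating aldol, and the α-methyl aldehyde may epimerise under the Lewis-acidic conditions. The fallback forms C7–C8 instead of C8–C9, sets out from 27 and returns at 33. Addition of EtMgBr to 27 gives the secondary alcohol F6, and Dess–Martin oxidation gives the ethyl ketone F7. Its (E)-boron enolate ((c-Hex)2BCl, Et3N) adds to (R)-2,3-O-isopropylideneglyceraldehyde in an anti-aldol reaction with Felkin control at the α-alkoxy aldehyde, giving the C9 ketone F8. Evans–Saksena reduction of F8, directed by the C7 hydroxyl, gives 33.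

Further compounds
F1 | step 5 | (R)-3-{[(tert-butyldimethylsilyl)oxy]methyl}hex-5-en-3-ol | CC[C@](O)(CO[Si](C)(C)C(C)(C)C)CC=C
F2 | step 5 | triethylsilyl ether of F1 | CC[C@](O[Si](CC)(CC)CC)(CO[Si](C)(C)C(C)(C)C)CC=C
F3 | step 5 | (R)-3-{[(tert-butyldimethylsilyl)oxy]methyl}-3-[(triethylsilyl)oxy]pentanal | CC[C@](O[Si](CC)(CC)CC)(CO[Si](C)(C)C(C)(C)C)CC=O
F4 | step 5 | (3R,4S,6R)-6-{[(tert-butyldimethylsilyl)oxy]methyl}-3-methyl-6-[(triethylsilyl)oxy]oct-1-en-4-ol | CC[C@](O[Si](CC)(CC)CC)(CO[Si](C)(C)C(C)(C)C)C[C@H](O)[C@H](C)C=C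
F5 | step 30 | open-chain C21 3,5-diketo ester of 14 with the chain of 43 (alkenylstannane and alkenyl iodide both present) | I/C(C)=C/[C@@](C)(O[Si](CC)(CC)CC)CC[C@@H](OC)[C@@H](C)[C@@H](O2)[C@H](C)[C@H](O[Si]2(C(C)(C)C)C(C)(C)C)[C@H](O[Si](CC)(CC)CC)C(=O)CC(=O)CC(=O)O[C@H]1C[C@](CC)(/C=C/[Sn](CCCC)(CCCC)CCCC)OC(=O)[C@H]1C
F6 | step 20 | secondary alcohol from 27 and EtMgBr (C9 carbinol, both epimers) | CC#C[C@@](C)(O[Si](CC)(CC)CC)CC[C@@H](OC)[C@@H](C)C(O)CC
F7 | step 20 | C8–C16 ethyl ketone (C9 ketone, 11-OMe, 14-OTES, alkyne) | CC#C[C@@](C)(O[Si](CC)(CC)CC)CC[C@@H](OC)[C@@H](C)C(=O)CC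
F8 | step 20 | C5–C16 anti-aldol adduct (C9 ketone, 7-OH, 7-OH/8-Me anti, 5,6-O-isopropylidene) | CC#C[C@@](C)(O[Si](CC)(CC)CC)CC[C@@H](OC)[C@@H](C)C(=O)[C@H](C)[C@H](O)[C@H]1COC(C)(C)O1
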